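Take the easy step first: the spring run and the flask carry the same second substrate and free catalyst, and they differ in the charge of starting material.

- spring: starting material 1.3 M; second substrate 2 M; free catalyst 3.4 mM; run made earlier
- flask: starting material 2.0 M; second substrate 2.00 M; free catalyst 3.4 mM; time 20 min

spring run (percent of the starting material charged)

| time / min | target / % | starting material / % |
|---|---|---|
| 1.00 | 7.0 | 93.7 |
| 3.00 | 19.4 | 80.1 |
| 6.00 | 35.9 | 63.8 |
| 8.00 | 45.5 | 54.9 |
| 12.0 | 60.0 | 39.8 |
| 15.0 | 69.0 | 30.6 |
| 20.0 | 78.7 | 20.9 |

(scatter of a reading: 0.3 percentage points)

- steps under discussion: starting material + free catalyst <-> catalyst intermediate A; catalyst intermediate A -> free catalyst + target; second substrate + free catalyst <-> catalyst intermediate B; catalyst intermediate B -> free catalyst + second product; second substrate <-> dormant form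

- concentration of target at 20 min, in M
- concentration of starting material at 20 min, in M

From the last spring reading take k = 0.0783 min⁻¹, the pseudo-first-order constant: the logarithm of charged over left, divided by time. Integrated, the rate gives a fraction left, exp(−kt), in which the charge cancels. Carried to the flask, that leaves 0.418 M, the lower bound as long as the rate rises no faster than in proportion to starting material. For the upper bound, suppose a rate independent of starting material: the flask then loses the same molarity as the spring run, leaving 0.972 M.

Now tighten. Read the constant over the first 3.00 min of the spring run, where its starting material stood highest: 0.0740 min⁻¹, less than k. This leaves 0.456 M, but the flask starts at 2.0 M, more than the 1.3 M of the spring run, so this is an estimate and not a strict bound, and my working bracket runs from 0.418 M to 0.456 M. The last spring reading sums to 99.6%, so take target in the flask as the rest of the charge, from 1.54 M to 1.58 M.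

The forecast reads the run as “nearly first order in starting material” and gives 0.45 M of starting material and 1.55 M of target, inside the bracket.

The flask gives 0.421 M of starting material and 1.58 M of target, at the lower end of the starting-material bracket, and the forecast is right within its margins.

    starting material + free catalyst ⇌ catalyst intermediate A (K = 1.14 M⁻¹, k = 0.419 M⁻¹ s⁻¹)
    catalyst intermediate A → free catalyst + target (k = 20.1 s⁻¹)
    second substrate + free catalyst ⇌ catalyst intermediate B (K = 0.739 M⁻¹, k = 0.690 M⁻¹ s⁻¹)
    catalyst intermediate B → free catalyst + second product (k = 7.49 s⁻¹)
    second substrate ⇌ dormant form (K = 0.470, k = 5.12 × 10⁻⁴ s⁻¹)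

The 21.1% of starting material left in the flask returns a constant of 0.0779 min⁻¹. Now carry k to the neighbour charged with 1.40 mM of free catalyst, scaling it by the catalyst ratio: exp(−kt) then leaves 52.5%. That neighbour shows 54.0% left, which is 1.08 M of starting material beside 0.920 M of target.

The earlier runs and the new flask were generated by integration for substances that don't exist; noise was put on by code.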